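The decalin is cut at C5–C10 and C8–C9. In ring B the C6=C7 alkene lies beside the oxygenated C8, so the enone is read backwards as a cyclohexenyl silyl ether arising from a 1-silyloxydiene (C5 to C8) and an enal alkene (C9=C10), joined through the ring A chain C1–C4. A single amine-catalysed intramolecular Diels–Alder reaction of an achiral trienal thus closes rings A and B and sets C5, C9 and C10. The precursor is open-chain (2E,8E,10E)-3,7,7-trimethyl-11-(triisopropylsilyloxy)undeca-2,8,10-trienal, whose TIPS group withstands the acidic medium. The C11 aldehyde of the adduct is then grown into the side chain by B-alkyl Suzuki coupling.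

Key step: step 8

Remark: locants C1–C20 in the explanations follow labdane numbering (decalin C1–C10, side chain C11–C16, angular methyl C20). The (2R,5R) catalyst, CN1C(=O)[C@@H](Cc2ccccc2)N[C@H]1C(C)(C)C, is specified on the assumption that the usual shielding model of this imidazolidinone (attack anti to the benzyl group of the E-iminium ion) also holds for a β,β-disubstituted enal.

Step 1
Reactants: 1 2,2-dimethylpent-4-enal
Product: 2 1-methoxy-3,3-dimethylhexa-1,5-diene (E/Z mixture)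
Conditions: MeOCH2PPh3Cl, KOtBu, THF, 0 °C → rt
Reagents that add atoms: (methoxymethyl)triphenylphosphonium chloride, COC[P+](c1ccccc1)(c1ccccc1)c1ccccc1.[Cl-]
Why: Wittig olefination of the non-enolisable α-quaternary aldehyde with the methoxymethylene ylide adds the future C6 as an enol ether, which also masks the aldehyde during the later hydroboration; the enol ether geometry is of no consequence.

Step 2
Reactants: 3 ethyl acetoacetate
Product: 5 ethyl (2E)-3-{[(trifluoromethyl)sulfonyl]oxy}but-2-enoate, via tetramethylammonium enolate 4 (not isolated)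
Conditions: 25% aq. Me4NOH, Tf2O, hexane, 5 °C → rt
Reagents that add atoms: trifluoromethanesulfonic anhydride, O=S(=O)(OS(=O)(=O)C(F)(F)F)C(F)(F)F
Why: Stereoselective enol triflate formation from a β-keto ester: the non-chelated ammonium enolate prefers the geometry with the enolate oxygen anti to the ester, and O-sulfonylation traps it as the (E)-triflate that will place the tether trans to the ester.

Step 3
Reactants: 2 1-methoxy-3,3-dimethylhexa-1,5-diene; 5 ethyl (2E)-3-{[(trifluoromethyl)sulfonyl]oxy}but-2-enoate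
Product: 8 ethyl (2E)-3,7,7-trimethyl-9-oxonon-2-enoate, via B-alkyl-9-BBN adduct 6 (not isolated), via coupled enol ether 7 (not isolated)
Conditions: 2, 9-BBN, THF, 0 °C → rt; then 5, PdCl2(dppf) (5 mol%), K3PO4, THF/DMF/H2O, 50 °C; then 1 M HCl, THF, rt
Reagents that add atoms: water, O
Why: 9-BBN hydroborates only the monosubstituted alkene (anti-Markovnikov), B-alkyl Suzuki–Miyaura coupling with retention at the enol triflate forms C1–C10 and the (E)-trisubstituted enoate, and acid hydrolysis of the enol ether unveils the C6 aldehyde.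

Step 4
Reactants: 8 ethyl (2E)-3,7,7-trimethyl-9-oxonon-2-enoate; 9 (triphenylphosphoranylidene)acetaldehyde
Product: 10 ethyl (2E,9E)-3,7,7-trimethyl-11-oxoundeca-2,9-dienoate
Conditions: 9 (1.3 equiv), toluene, 80 °C
Reagents that add atoms: none
Why: Wittig reaction of the unhindered aliphatic aldehyde with the stabilised formylmethylene ylide is E-selective and leaves the β,β-disubstituted enoate untouched.

Step 5
Reactants: 10 ethyl (2E,9E)-3,7,7-trimethyl-11-oxoundeca-2,9-dienoate
Product: 11 ethyl (2E,8E,10E)-3,7,7-trimethyl-11-[(triisopropylsilyl)oxy]undeca-2,8,10-trienoate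
Conditions: TIPSOTf, Et3N, CH2Cl2, −78 → 0 °C
Reagents that add atoms: triisopropylsilyl trifluoromethanesulfonate, CC(C)[Si](C(C)C)(C(C)C)OS(=O)(=O)C(F)(F)F
Why: Soft enolisation (O-silylation of the enal, then γ-deprotonation at C5 by the amine) should give the 1-silyloxy-1,3-diene, the s-trans enal leading to the E enol ether and the bulky quaternary C4 enforcing E at C5=C6, while the ester is not enolised under these conditions.

Step 6
Reactants: 11 ethyl (2E,8E,10E)-3,7,7-trimethyl-11-[(triisopropylsilyl)oxy]undeca-2,8,10-trienoate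
Product: 12 (2E,8E,10E)-3,7,7-trimethyl-11-[(triisopropylsilyl)oxy]undeca-2,8,10-trien-1-ol
Conditions: i-Bu2AlH (2.5 equiv), CH2Cl2, −78 °C; aq. potassium sodium tartrate
Reagents that add atoms: none
Why: Diisobutylaluminium hydride reduces the conjugated ester to the allylic alcohol (1,2-reduction) at low temperature, and the non-acidic tartrate work-up spares the silyl dienol ether.

Step 7
Reactants: 12 (2E,8E,10E)-3,7,7-trimethyl-11-[(triisopropylsilyl)oxy]undeca-2,8,10-trien-1-ol
Product: 13 (2E,8E,10E)-3,7,7-trimethyl-11-[(triisopropylsilyl)oxy]undeca-2,8,10-trienal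
Conditions: activated MnO2 (excess), CH2Cl2, rt
Reagents that add atoms: none
Why: Allylic oxidation with MnO2 is neutral and selective, so the (E)-enal should form without touching the dienol ether.

Step 8
Reactants: 13 (2E,8E,10E)-3,7,7-trimethyl-11-[(triisopropylsilyl)oxy]undeca-2,8,10-trienal
Product: 16 (1S,2R,4aR,8aR)-5,5,8a-trimethyl-2-[(triisopropylsilyl)oxy]-1,2,4a,5,6,7,8,8a-octahydronaphthalene-1-carbaldehyde, via trienyl iminium trifluoroacetate 14 (not isolated), via cycloadduct iminium trifluoroacetate 15 (not isolated)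
Conditions: (2R,5R)-5-benzyl-2-tert-butyl-3-methylimidazolidin-4-one (20 mol%), CF3CO2H (20 mol%), MeCN/H2O 98:2, −20 °C → rt
Reagents that add atoms: none
Why: Proposed new method: the amine salt condenses with enal 13 to the E-configured unsaturated iminium ion 14, whose lowered LUMO at C9=C10 is attacked by the silyloxydiene through its largest HOMO coefficient at C5 (C5 to C10), either in an asynchronous [4+2] or as a vinylogous Mukaiyama–Michael addition followed by enamine-to-silyloxycarbenium aldol closure of C8–C9, and hydrolysis of 15 releases 16 and the catalyst. The closest known reaction type is the imidazolidinone-catalysed intramolecular Diels–Alder reaction of (E,E,E)-trienals to trans-fused bicycles, here extended to a β,β-disubstituted enal that creates the quaternary C10 beside the neopentyl C5. Ring A closes as the tether ring (6-exo-trig attack of C5 on C10 across the C1–C4 chain) and ring B as the six-membered cycloadduct ring (C8–C9, 6-exo-trig in the stepwise picture). C10 is set by the benzyl group of the (2R,5R) catalyst, which blocks one face of the iminium ion; C9 follows from suprafacial addition to the E-enal (C11 cis to the C10 methyl), C5 from the endo transition state of the E-configured C5=C6 (trans ring fusion), and C8 from the E enol ether (oxygen cis to C11, erased later). The step needs endo over exo, a single π-face and retention of the enal geometry; the tether and the matched polarity fix the regiochemistry, the geminal methyls at C4 favour the folded conformer, and the TIPS group keeps the dienol ether from hydrolysing in the acidic aqueous medium.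

Step 9
Reactants: 16 (1S,2R,4aR,8aR)-5,5,8a-trimethyl-2-[(triisopropylsilyl)oxy]-1,2,4a,5,6,7,8,8a-octahydronaphthalene-1-carbaldehyde
Product: 17 {[(1S,2R,4aR,8aR)-1-ethenyl-5,5,8a-trimethyl-1,2,4a,5,6,7,8,8a-octahydronaphthalen-2-yl]oxy}tri(propan-2-yl)silane
Conditions: Ph3PCH3Br, KN(SiMe3)2, THF, 0 °C; then 16, −78 → 0 °C
Reagents that add atoms: methyltriphenylphosphonium bromide, C[P+](c1ccccc1)(c1ccccc1)c1ccccc1.[Br-]
Why: Wittig methylenation with the non-stabilised ylide is fast even for hindered aldehydes and is run cold so that addition outpaces enolisation at C9, whose substituent stays equatorial.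

Step 10
Reactants: 18 tert-butyl(diphenyl)(prop-2-yn-1-yloxy)silane
Product: 20 tert-butyl 4-{[tert-butyl(diphenyl)silyl]oxy}but-2-ynoate, via lithium acetylide 19 (not isolated)
Conditions: n-BuLi, THF, −78 °C; then Boc2O, −78 → 0 °C
Reagents that add atoms: di-tert-butyl dicarbonate, CC(C)(C)OC(=O)OC(=O)OC(C)(C)C
Why: C-Acylation of the lithium acetylide with the dicarbonate gives the tert-butyl ynoate directly (alkynoate synthesis by acetylide acylation).

Step 11
Reactants: 20 tert-butyl 4-{[tert-butyl(diphenyl)silyl]oxy}but-2-ynoate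
Product: 21 tert-butyl (2Z)-4-{[tert-butyl(diphenyl)silyl]oxy}-3-iodobut-2-enoate
Conditions: NaI, AcOH, 70 °C
Reagents that add atoms: sodium iodide, [Na+].[I-]
Why: Hydroiodination by conjugate addition of iodide and anti protonation should give, under kinetic control, the (Z)-β-iodoenoate with iodine cis to the ester, which fixes the later E geometry of C13=C14; the tert-butyl ester and the TBDPS ether tolerate warm acetic acid.

Step 12
Reactants: 17 {[(1S,2R,4aR,8aR)-1-ethenyl-5,5,8a-trimethyl-1,2,4a,5,6,7,8,8a-octahydronaphthalen-2-yl]oxy}tri(propan-2-yl)silane; 21 tert-butyl (2Z)-4-{[tert-butyl(diphenyl)silyl]oxy}-3-iodobut-2-enoate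
Product: 23 tert-butyl (2E)-3-({[tert-butyl(diphenyl)silyl]oxy}methyl)-5-[(1S,2R,4aR,8aR)-5,5,8a-trimethyl-2-[(triisopropylsilyl)oxy]-1,2,4a,5,6,7,8,8a-octahydronaphthalen-1-yl]pent-2-enoate, via B-alkyl-9-BBN adduct 22 (not isolated)
Conditions: 17, 9-BBN, THF, rt → 40 °C; then 21, PdCl2(dppf) (10 mol%), AsPh3 (10 mol%), Cs2CO3, DMF/THF/H2O, rt
Reagents that add atoms: none
Why: 9-BBN hydroborates only the monosubstituted vinyl group (anti-Markovnikov; the C6=C7 ring alkene is inert), and B-alkyl Suzuki–Miyaura coupling with the vinyl iodide proceeds with retention of alkene geometry to form C12–C13.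

Step 13
Reactants: 23 tert-butyl (2E)-3-({[tert-butyl(diphenyl)silyl]oxy}methyl)-5-[(1S,2R,4aR,8aR)-5,5,8a-trimethyl-2-[(triisopropylsilyl)oxy]-1,2,4a,5,6,7,8,8a-octahydronaphthalen-1-yl]pent-2-enoate
Product: 24 tert-butyl (2E)-3-(hydroxymethyl)-5-[(1S,2R,4aR,8aR)-2-hydroxy-5,5,8a-trimethyl-1,2,4a,5,6,7,8,8a-octahydronaphthalen-1-yl]pent-2-enoate
Conditions: TBAF (4 equiv), THF, rt → 45 °C
Reagents that add atoms: none
Why: Fluoride cleaves both silyl ethers (global desilylation), the tert-butyl enoate is inert, and the C16 hydroxyl, trans to the ester, cannot lactonise.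

Step 14
Reactants: 24 tert-butyl (2E)-3-(hydroxymethyl)-5-[(1S,2R,4aR,8aR)-2-hydroxy-5,5,8a-trimethyl-1,2,4a,5,6,7,8,8a-octahydronaphthalen-1-yl]pent-2-enoate
Product: 25 tert-butyl (2E)-3-[(acetyloxy)methyl]-5-[(1S,2R,4aR,8aR)-2-hydroxy-5,5,8a-trimethyl-1,2,4a,5,6,7,8,8a-octahydronaphthalen-1-yl]pent-2-enoate
Conditions: Ac2O (1.1 equiv), pyridine, CH2Cl2, 0 °C
Reagents that add atoms: acetic anhydride, CC(=O)OC(C)=O
Why: Selective esterification: the unhindered primary allylic alcohol is acylated far faster than the axial C8 alcohol, which is shielded by the C9 side chain and the 1,3-diaxial C10 methyl.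

Step 15
Reactants: 25 tert-butyl (2E)-3-[(acetyloxy)methyl]-5-[(1S,2R,4aR,8aR)-2-hydroxy-5,5,8a-trimethyl-1,2,4a,5,6,7,8,8a-octahydronaphthalen-1-yl]pent-2-enoate
Product: 26 tert-butyl (2E)-3-[(acetyloxy)methyl]-5-[(1S,4aR,8aR)-5,5,8a-trimethyl-2-oxo-1,2,4a,5,6,7,8,8a-octahydronaphthalen-1-yl]pent-2-enoate
Conditions: Dess–Martin periodinane, NaHCO3, CH2Cl2, 0 °C → rt
Reagents that add atoms: none
Why: Buffered Dess–Martin oxidation of the secondary allylic alcohol gives the 6-en-8-one, and C9 keeps its equatorial, thermodynamically preferred configuration.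

Step 16
Reactants: 26 tert-butyl (2E)-3-[(acetyloxy)methyl]-5-[(1S,4aR,8aR)-5,5,8a-trimethyl-2-oxo-1,2,4a,5,6,7,8,8a-octahydronaphthalen-1-yl]pent-2-enoate
Product: 27 (2E)-3-[(acetyloxy)methyl]-5-[(1S,4aR,8aR)-5,5,8a-trimethyl-2-oxo-1,2,4a,5,6,7,8,8a-octahydronaphthalen-1-yl]pent-2-enoic acid (CNP0333671.1)
Conditions: CF3CO2H/CH2Cl2 1:4, 0 °C → rt
Reagents that add atoms: none
Why: Acidolysis of the tert-butyl ester (loss of isobutene) frees the acid without affecting the acetate, the enone or the alkene geometry.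

Compound list
1 | 2,2-dimethylpent-4-enal | C=CCC(C)(C)C=O | starting material
2 | 1-methoxy-3,3-dimethylhexa-1,5-diene (E/Z mixture) | COC=CC(C)(C)CC=C | intermediate
3 | ethyl acetoacetate | CCOC(=O)CC(C)=O | starting material
4 | tetramethylammonium (E)-enolate of ethyl acetoacetate | CCOC(=O)/C=C(\C)[O-].C[N+](C)(C)C | intermediate (not isolated)
5 | ethyl (2E)-3-{[(trifluoromethyl)sulfonyl]oxy}but-2-enoate | CCOC(=O)/C=C(\C)OS(=O)(=O)C(F)(F)F | intermediate
6 | 9-(6-methoxy-4,4-dimethylhex-5-en-1-yl)-9-borabicyclo[3.3.1]nonane | COC=CC(C)(C)CCCB1C2CCCC1CCC2 | intermediate (not isolated)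
7 | ethyl (2E)-9-methoxy-3,7,7-trimethylnona-2,8-dienoate (8E/Z mixture) | CCOC(=O)/C=C(\C)CCCC(C)(C)C=COC | intermediate (not isolated)
8 | ethyl (2E)-3,7,7-trimethyl-9-oxonon-2-enoate | CCOC(=O)/C=C(\C)CCCC(C)(C)CC=O | intermediate
9 | (triphenylphosphoranylidene)acetaldehyde | O=CC=P(c1ccccc1)(c1ccccc1)c1ccccc1 | starting material
10 | ethyl (2E,9E)-3,7,7-trimethyl-11-oxoundeca-2,9-dienoate | CCOC(=O)/C=C(\C)CCCC(C)(C)C/C=C/C=O | intermediate
11 | ethyl (2E,8E,10E)-3,7,7-trimethyl-11-[(triisopropylsilyl)oxy]undeca-2,8,10-trienoate | CCOC(=O)/C=C(\C)CCCC(C)(C)/C=C/C=C/O[Si](C(C)C)(C(C)C)C(C)C | intermediate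
12 | (2E,8E,10E)-3,7,7-trimethyl-11-[(triisopropylsilyl)oxy]undeca-2,8,10-trien-1-ol | OC/C=C(\C)CCCC(C)(C)/C=C/C=C/O[Si](C(C)C)(C(C)C)C(C)C | intermediate
13 | (2E,8E,10E)-3,7,7-trimethyl-11-[(triisopropylsilyl)oxy]undeca-2,8,10-trienal | O=C/C=C(\C)CCCC(C)(C)/C=C/C=C/O[Si](C(C)C)(C(C)C)C(C)C | intermediate
14 | iminium trifluoroacetate of 13 with the (2R,5R) imidazolidinone (E at C=N) | CN1C(=O)[C@@H](Cc2ccccc2)/[N+](=C\C=C(/C)CCCC(C)(C)/C=C/C=C/O[Si](C(C)C)(C(C)C)C(C)C)[C@H]1C(C)(C)C.[O-]C(=O)C(F)(F)F | intermediate (not isolated)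
15 | iminium trifluoroacetate of cycloadduct 16 with the (2R,5R) imidazolidinone | CN1C(=O)[C@@H](Cc2ccccc2)[N+](=C[C@@H]3[C@H](O[Si](C(C)C)(C(C)C)C(C)C)C=C[C@@H]4C(C)(C)CCC[C@@]34C)[C@H]1C(C)(C)C.[O-]C(=O)C(F)(F)F | intermediate (not isolated)
16 | (1S,2R,4aR,8aR)-5,5,8a-trimethyl-2-[(triisopropylsilyl)oxy]-1,2,4a,5,6,7,8,8a-octahydronaphthalene-1-carbaldehyde (trans-fused; CHO, OTIPS and angular methyl on one face) | O=C[C@@H]1[C@H](O[Si](C(C)C)(C(C)C)C(C)C)C=C[C@@H]2C(C)(C)CCC[C@@]12C | intermediate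
17 | {[(1S,2R,4aR,8aR)-1-ethenyl-5,5,8a-trimethyl-1,2,4a,5,6,7,8,8a-octahydronaphthalen-2-yl]oxy}tri(propan-2-yl)silane | C=C[C@@H]1[C@H](O[Si](C(C)C)(C(C)C)C(C)C)C=C[C@@H]2C(C)(C)CCC[C@@]12C | intermediate
18 | tert-butyl(diphenyl)(prop-2-yn-1-yloxy)silane | C#CCO[Si](c1ccccc1)(c1ccccc1)C(C)(C)C | starting material
19 | lithium acetylide of 18 | [Li]C#CCO[Si](c1ccccc1)(c1ccccc1)C(C)(C)C | intermediate (not isolated)
20 | tert-butyl 4-{[tert-butyl(diphenyl)silyl]oxy}but-2-ynoate | CC(C)(C)OC(=O)C#CCO[Si](c1ccccc1)(c1ccccc1)C(C)(C)C | intermediate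
21 | tert-butyl (2Z)-4-{[tert-butyl(diphenyl)silyl]oxy}-3-iodobut-2-enoate | CC(C)(C)OC(=O)/C=C(\I)CO[Si](c1ccccc1)(c1ccccc1)C(C)(C)C | intermediate
22 | 9-{2-[(1S,2R,4aR,8aR)-5,5,8a-trimethyl-2-[(triisopropylsilyl)oxy]-1,2,4a,5,6,7,8,8a-octahydronaphthalen-1-yl]ethyl}-9-borabicyclo[3.3.1]nonane | C(C[C@@H]1[C@H](O[Si](C(C)C)(C(C)C)C(C)C)C=C[C@@H]2C(C)(C)CCC[C@@]12C)B3C4CCCC3CCC4 | intermediate (not isolated)
23 | tert-butyl (2E)-3-({[tert-butyl(diphenyl)silyl]oxy}methyl)-5-[(1S,2R,4aR,8aR)-5,5,8a-trimethyl-2-[(triisopropylsilyl)oxy]-1,2,4a,5,6,7,8,8a-octahydronaphthalen-1-yl]pent-2-enoate | CC(C)(C)[Si](c3ccccc3)(c4ccccc4)OC/C(=C/C(=O)OC(C)(C)C)CC[C@@H]1[C@H](O[Si](C(C)C)(C(C)C)C(C)C)C=C[C@@H]2C(C)(C)CCC[C@@]12C | intermediate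
24 | tert-butyl (2E)-3-(hydroxymethyl)-5-[(1S,2R,4aR,8aR)-2-hydroxy-5,5,8a-trimethyl-1,2,4a,5,6,7,8,8a-octahydronaphthalen-1-yl]pent-2-enoate | OC/C(=C/C(=O)OC(C)(C)C)CC[C@@H]1[C@H](O)C=C[C@@H]2C(C)(C)CCC[C@@]12C | intermediate
25 | tert-butyl (2E)-3-[(acetyloxy)methyl]-5-[(1S,2R,4aR,8aR)-2-hydroxy-5,5,8a-trimethyl-1,2,4a,5,6,7,8,8a-octahydronaphthalen-1-yl]pent-2-enoate | CC(=O)OC/C(=C/C(=O)OC(C)(C)C)CC[C@@H]1[C@H](O)C=C[C@@H]2C(C)(C)CCC[C@@]12C | intermediate
26 | tert-butyl (2E)-3-[(acetyloxy)methyl]-5-[(1S,4aR,8aR)-5,5,8a-trimethyl-2-oxo-1,2,4a,5,6,7,8,8a-octahydronaphthalen-1-yl]pent-2-enoate | CC(=O)OC/C(=C/C(=O)OC(C)(C)C)CC[C@@H]1C(=O)C=C[C@@H]2C(C)(C)CCC[C@@]12C | intermediate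
27 | (2E)-3-[(acetyloxy)methyl]-5-[(1S,4aR,8aR)-5,5,8a-trimethyl-2-oxo-1,2,4a,5,6,7,8,8a-octahydronaphthalen-1-yl]pent-2-enoic acid | CC(=O)OC/C(=C/C(=O)O)CC[C@@H]1C(=O)C=C[C@@H]2C(C)(C)CCC[C@@]12C | target

Total step count: 16 (steps 2, 10 and 11 prepare the two coupling partners).
Longest linear sequence: 13 steps (1, 3, 4, 5, 6, 7, 8, 9, 12, 13, 14, 15, 16).

Steps most likely to fail

Step 8. The hindered β,β-disubstituted enal may condense only slowly with the amine. The C9=C10 geometry may scramble through a dienamine, the dienol ether may hydrolyse, or silanol may be eliminated from the adduct. Any of these would lower conversion, the endo/exo ratio or the enantiomeric purity. Fallback with known chemistry, setting out from 13 and returning at 16: a purely thermal intramolecular Diels–Alder reaction (toluene, BHT, 150 °C, sealed tube) should give, after chromatographic removal of the cis-fused isomer, the racemic trans-fused aldehyde F1. NaBH4 in methanol reduces it to the racemic alcohol F2. Esterification with (S)-O-methylmandelic acid (DCC, DMAP) gives two diastereomeric esters that are separated by chromatography, the one with the wanted decalin configuration being the mandelate F3. K2CO3 in methanol frees the enantiopure alcohol F4, and Dess–Martin oxidation leads back to 16.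

Step 12. The vinyl group sits between the quaternary C10 and the silyloxy-bearing C8. Hydroboration may therefore be slow, and the congested alkylborane may transmetalate sluggishly, so that protodeboronation or β-hydride elimination competes with coupling. Fallback, setting out from 17 and returning at 23: hydroboration with 9-BBN followed by oxidation with NaBO3·4H2O gives the primary alcohol F5. Iodination (I2, PPh3, imidazole) gives the iodide F6, and zinc insertion (Zn dust, LiCl, THF) the alkylzinc iodide F7. Negishi coupling of F7 with 21 (Pd(PPh3)4, THF/DMF) rejoins the route at 23.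

Step 9. The basic ylide may enolise the hindered aldehyde instead of adding to it, which would epimerise C9 or expel the axial C8 silyloxy group by an E1cB pathway. Fallback, setting out from 16 and returning at 17: addition of the far less basic Me3SiCH2MgCl in the presence of CeCl3 (THF, −78 °C) gives the β-hydroxysilane F8, and Peterson elimination with KH in THF gives 17.

Further compounds
F1 | step 8 | racemic (1S,2R,4aR,8aR)-5,5,8a-trimethyl-2-[(triisopropylsilyl)oxy]-1,2,4a,5,6,7,8,8a-octahydronaphthalene-1-carbaldehyde (both enantiomers) | O=C[C@@H]1[C@H](O[Si](C(C)C)(C(C)C)C(C)C)C=C[C@@H]2C(C)(C)CCC[C@@]12C.O=C[C@H]1[C@@H](O[Si](C(C)C)(C(C)C)C(C)C)C=C[C@H]2C(C)(C)CCC[C@]12C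
F2 | step 8 | racemic [(1R,2R,4aR,8aR)-5,5,8a-trimethyl-2-[(triisopropylsilyl)oxy]-1,2,4a,5,6,7,8,8a-octahydronaphthalen-1-yl]methanol (both enantiomers) | OC[C@@H]1[C@H](O[Si](C(C)C)(C(C)C)C(C)C)C=C[C@@H]2C(C)(C)CCC[C@@]12C.OC[C@H]1[C@@H](O[Si](C(C)C)(C(C)C)C(C)C)C=C[C@H]2C(C)(C)CCC[C@]12C
F3 | step 8 | [(1R,2R,4aR,8aR)-5,5,8a-trimethyl-2-[(triisopropylsilyl)oxy]-1,2,4a,5,6,7,8,8a-octahydronaphthalen-1-yl]methyl (2S)-methoxy(phenyl)acetate | CO[C@@H](c3ccccc3)C(=O)OC[C@@H]1[C@H](O[Si](C(C)C)(C(C)C)C(C)C)C=C[C@@H]2C(C)(C)CCC[C@@]12C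
F4 | step 8 | [(1R,2R,4aR,8aR)-5,5,8a-trimethyl-2-[(triisopropylsilyl)oxy]-1,2,4a,5,6,7,8,8a-octahydronaphthalen-1-yl]methanol | OC[C@@H]1[C@H](O[Si](C(C)C)(C(C)C)C(C)C)C=C[C@@H]2C(C)(C)CCC[C@@]12C
F5 | step 12 | 2-[(1S,2R,4aR,8aR)-5,5,8a-trimethyl-2-[(triisopropylsilyl)oxy]-1,2,4a,5,6,7,8,8a-octahydronaphthalen-1-yl]ethanol | OCC[C@@H]1[C@H](O[Si](C(C)C)(C(C)C)C(C)C)C=C[C@@H]2C(C)(C)CCC[C@@]12C
F6 | step 12 | {[(1S,2R,4aR,8aR)-1-(2-iodoethyl)-5,5,8a-trimethyl-1,2,4a,5,6,7,8,8a-octahydronaphthalen-2-yl]oxy}tri(propan-2-yl)silane | ICC[C@@H]1[C@H](O[Si](C(C)C)(C(C)C)C(C)C)C=C[C@@H]2C(C)(C)CCC[C@@]12C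
F7 | step 12 | {2-[(1S,2R,4aR,8aR)-5,5,8a-trimethyl-2-[(triisopropylsilyl)oxy]-1,2,4a,5,6,7,8,8a-octahydronaphthalen-1-yl]ethyl}zinc iodide | I[Zn]CC[C@@H]1[C@H](O[Si](C(C)C)(C(C)C)C(C)C)C=C[C@@H]2C(C)(C)CCC[C@@]12C
F8 | step 9 | 1-[(1R,2R,4aR,8aR)-5,5,8a-trimethyl-2-[(triisopropylsilyl)oxy]-1,2,4a,5,6,7,8,8a-octahydronaphthalen-1-yl]-2-(trimethylsilyl)ethanol (carbinol epimers) | C[Si](C)(C)CC(O)[C@@H]1[C@H](O[Si](C(C)C)(C(C)C)C(C)C)C=C[C@@H]2C(C)(C)CCC[C@@]12C
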